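**Retrosynthetic overview**
1. Target ⇒ two molecules of suberosenone, joined by Michael addition of the C3 enolate of one onto the exo-methylene of the other.
2. Suberosenone ⇒ tricyclic enone 12 (α′-aminomethylation, enone hydrogenation, amine elimination).
3. Ring A (cyclopentenone) ⇒ aldol condensation of a 1,4-diketone onto the bridging ketone of a bicyclo[3.2.1]octan-8-one.
4. Two-carbon bridge (C5–C11 bond) ⇒ intramolecular tert-alkylation of a cyclohexanone silyl enol ether.
5. Key step: the quaternary C9 centre (C9–C10 bond) ⇒ Claisen [3,3] rearrangement of the O-(2-methylallyl) ether of formylated (S)-pulegone. Ring order: cyclohexane (pulegone) → bridge ring → ring A → dimer.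

Assumption: the C8 methyl configuration in the SMILES is (S), which corresponds to (S)-(−)-pulegone; this is taken as purchased.

Atom labels used below (monomer): C1(=CH2)–C2(=O)–C3H2–C4H–C5H–C6H2–C7H2–C8H(CH3)–C9; C9 is also bonded to C1, C4 and C10; C10H2–C11(CH3)2–C5.

**Step 1**
Reactants: 1, (S)-(−)-pulegone; 2, ethyl formate
Product: 3, (3S)-2-(hydroxymethylidene)-3-methyl-6-(propan-2-ylidene)cyclohexan-1-one (enolised keto-aldehyde; the formyl carbon is the future C1, on C9)
Conditions: NaH, HCO2Et, cat. EtOH, THF, 0 → 25 °C; aq. HCl work-up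
Reagents that add atoms: ethyl formate, CCOC=O
Why: Crossed Claisen condensation (formylation) at the only free α-CH2, the other α-carbon being blocked by the isopropylidene; the pulegone stereocentre is untouched.

**Step 2**
Reactants: 3; 4, 3-bromo-2-methylprop-1-ene (methallyl bromide)
Product: 5, (1R,2S)-2-methyl-1-(2-methylprop-2-en-1-yl)-6-oxo-5-(propan-2-ylidene)cyclohexane-1-carbaldehyde
Conditions: K2CO3, DMF, 25 °C (O-alkylation); crude enol ether, xylenes, 140 °C
Reagents that add atoms: methallyl bromide, C=C(C)CBr
Why: O-allylation then Claisen [3,3] rearrangement through a chair transition state forms the C9–C10 bond anti to the C8 methyl (held pseudo-axial by A1,3 strain with the alkoxymethylene group), so methallyl is trans and CHO cis to the methyl; any directly C-alkylated material is the same compound.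

**Step 3**
Reactants: 5; 6, ethyltriphenylphosphonium bromide
Product: 7, (2R,3S)-3-methyl-2-(2-methylprop-2-en-1-yl)-2-[(Z)-prop-1-en-1-yl]-6-(propan-2-ylidene)cyclohexan-1-one
Conditions: EtPPh3Br, KHMDS, THF, −78 → 0 °C
Reagents that add atoms: ethyltriphenylphosphonium bromide, CC[P+](c1ccccc1)(c1ccccc1)c1ccccc1.[Br-]
Why: Wittig olefination, chemoselective for the aldehyde over the hindered conjugated ketone, turns the formyl group into a propenyl group (a masked acetonyl; alkene geometry is irrelevant).

**Step 4**
Reactants: 7
Product: 8, (2R,3S)-3-methyl-2-(2-methylprop-2-en-1-yl)-2-[(Z)-prop-1-en-1-yl]cyclohexan-1-one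
Conditions: KOH, EtOH/H2O, 75 °C, acetone distilled out
Reagents that add atoms: none
Why: Retro-aldol cleavage (hydration of the enone, loss of acetone) removes the isopropylidene blocking group; C9 is quaternary and cannot epimerise, and the temperature is kept below that needed for Cope rearrangement of the 1,5-diene.

**Step 5**
Reactants: 8
Product: 9, (2R,3S)-2-(2-chloro-2-methylpropyl)-3-methyl-2-[(Z)-prop-1-en-1-yl]cyclohexan-1-one
Conditions: HCl (g), CH2Cl2, −20 °C
Reagents that add atoms: hydrogen chloride, Cl
Why: Markovnikov hydrochlorination; the 1,1-disubstituted alkene (tertiary cation) reacts far faster than the 1,2-disubstituted propenyl group.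

**Step 6**
Reactants: 9
Product: 10, (1R,2S,5R)-2,6,6-trimethyl-1-[(Z)-prop-1-en-1-yl]bicyclo[3.2.1]octan-8-one
Conditions: TMSOTf, Et3N, CH2Cl2, 0 °C; then TiCl4, CH2Cl2, −78 → −40 °C
Reagents that add atoms: none
Why: Intramolecular Reetz-type α-tert-alkylation: the only possible silyl enol ether (C4=C5) captures the tertiary cation to form the C5–C11 bond, and the C5 configuration is forced because the bridge must span C9 and C5 on one face.

**Step 7**
Reactants: 10
Product: 11, (1S,2S,5R)-2,6,6-trimethyl-1-(2-oxopropyl)bicyclo[3.2.1]octan-8-one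
Conditions: Pd(OAc)2 (cat.), benzoquinone, HBF4, DMA/MeCN/H2O, 25 °C
Reagents that add atoms: water, O
Why: Wacker oxidation; water attacks the alkene carbon remote from the quaternary centre and the β-carbonyl, placing the ketone at C2.

**Step 8**
Reactants: 11
Product: 12, tricyclic enone (ring A = C9–C1H2–C2(=O)–C3H=C4 fused on the bicyclo[3.2.1]octane; 5R,8S,9S)
Conditions: KOH, MeOH, 60 °C
Reagents that add atoms: none
Why: Intramolecular aldol condensation of the methyl-ketone enolate onto the non-enolisable bridging ketone closes ring A (5-ring, enolexo).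

**Step 9**
Reactants: 12; 13, N,N-dimethylmethyleneiminium iodide (Eschenmoser's salt)
Product: 14, 1-[(dimethylamino)methyl] derivative of 12 (C1 epimers, irrelevant)
Conditions: LDA, THF, −78 °C; then 13, −78 → 0 °C
Reagents that add atoms: Eschenmoser's salt, C[N+](C)=C.[I-]
Why: Mannich reaction of the kinetic α′-enolate; C1H2 is the only acidic site because the γ-hydrogen is a bridgehead, so the future methylene is placed regiospecifically.

**Step 10**
Reactants: 14
Product: 15, 3,4-dihydro-14 (4S,5S,8S,9S; C1 epimers)
Conditions: H2 (1 atm), 10% Pd/C, EtOAc, 25 °C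
Reagents that add atoms: none
Why: Catalytic hydrogenation of the enone places H on C4 on the face of the three-carbon bridge, giving the cis-fused bicyclo[3.3.0]octane, the only unstrained ring fusion.

**Step 11**
Reactants: 15
Product: 16, suberosenone (4S,5S,8S,9S)
Conditions: MeI, CH2Cl2, 25 °C; then DBU
Reagents that add atoms: none
Why: N-quaternisation and E1cB elimination give the α-methylene ketone; C9 is quaternary, so only the exocyclic alkene can form.

**Step 12**
Reactants: 16 (two molecules)
Product: 17, target
Conditions: LiHMDS (0.5 equiv per 16), THF, −78 → −40 °C; AcOH quench at −78 °C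
Reagents that add atoms: none
Why: Michael addition of the cross-conjugated lithium enolate (C3) to the exo-methylene of a second molecule; C–C bond formation occurs on the face anti to the C5–C11 bridge (sets C3), and kinetic protonation of the hindered product enolate occurs anti to the C8′ methyl (sets C1′).

**Compound list**
1 | (S)-(−)-pulegone | C[C@H]1CCC(=C(C)C)C(=O)C1 | starting material
2 | ethyl formate | CCOC=O | starting material
3 | (3S)-2-(hydroxymethylidene)-3-methyl-6-(propan-2-ylidene)cyclohexan-1-one | C[C@H]1CCC(=C(C)C)C(=O)C1=CO | intermediate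
4 | 3-bromo-2-methylprop-1-ene | C=C(C)CBr | starting material
5 | (1R,2S)-2-methyl-1-(2-methylprop-2-en-1-yl)-6-oxo-5-(propan-2-ylidene)cyclohexane-1-carbaldehyde | C[C@H]1CCC(=C(C)C)C(=O)[C@]1(C=O)CC(C)=C | intermediate
6 | ethyltriphenylphosphonium bromide | CC[P+](c1ccccc1)(c1ccccc1)c1ccccc1.[Br-] | starting material
7 | (2R,3S)-3-methyl-2-(2-methylallyl)-2-[(Z)-prop-1-enyl]-6-(propan-2-ylidene)cyclohexan-1-one | C[C@H]1CCC(=C(C)C)C(=O)[C@]1(/C=C\C)CC(C)=C | intermediate
8 | (2R,3S)-3-methyl-2-(2-methylallyl)-2-[(Z)-prop-1-enyl]cyclohexan-1-one | C[C@H]1CCCC(=O)[C@]1(/C=C\C)CC(C)=C | intermediate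
9 | (2R,3S)-2-(2-chloro-2-methylpropyl)-3-methyl-2-[(Z)-prop-1-enyl]cyclohexan-1-one | C[C@H]1CCCC(=O)[C@]1(/C=C\C)CC(C)(C)Cl | intermediate
10 | (1R,2S,5R)-2,6,6-trimethyl-1-[(Z)-prop-1-enyl]bicyclo[3.2.1]octan-8-one | O=C1[C@@H]2CC[C@H](C)[C@@]1(/C=C\C)CC2(C)C | intermediate
11 | (1S,2S,5R)-2,6,6-trimethyl-1-(2-oxopropyl)bicyclo[3.2.1]octan-8-one | O=C1[C@@H]2CC[C@H](C)[C@@]1(CC(C)=O)CC2(C)C | intermediate
12 | tricyclic enone (C2=O, C3=C4) | O=C1C=C2[C@@H]3CC[C@H](C)[C@@]2(C1)CC3(C)C | intermediate
13 | N,N-dimethylmethyleneiminium iodide | C[N+](C)=C.[I-] | starting material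
14 | C1-(dimethylaminomethyl) enone | CN(C)CC1C(=O)C=C2[C@@H]3CC[C@H](C)[C@]12CC3(C)C | intermediate
15 | saturated Mannich base | CN(C)CC1C(=O)C[C@H]2[C@@H]3CC[C@H](C)[C@]12CC3(C)C | intermediate
16 | suberosenone | C=C1C(=O)C[C@H]2[C@@H]3CC[C@H](C)[C@]12CC3(C)C | intermediate
17 | target | C=C1C(=O)[C@H](C[C@@H]2C(=O)C[C@H]3[C@@H]4CC[C@H](C)[C@]23CC4(C)C)[C@H]2[C@@H]3CC[C@H](C)[C@]12CC3(C)C | target

**Totals**
Total steps: 12. Longest linear sequence: 12 (steps 1–12; step 12 joins two molecules of 16 from the same sequence).

**Steps most likely to fail, with fallbacks**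
1. Step 6 (bridge closure): the tertiary cation may eliminate or be trapped on oxygen. Fallback: use 2,3-dibromopropene in step 2 so the Claisen delivers a 2-bromoallyl group, close the bridge by Pd-catalysed intramolecular ketone α-alkenylation (gives the C11 exo-methylene bicycle), then convert =CH2 to CMe2 by cyclopropanation and hydrogenolysis.
2. Step 7 (Wacker oxidation of a hindered internal alkene): it may be slow or give the wrong regioisomer. Fallback: use Ph3P=C(OMe)CH3 in step 3 to carry a masked methyl ketone, hydrolyse and close ring A first (hydrindenone), and form the bridge last by γ-alkylation of its silyl dienol ether with the tertiary chloride.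
3. Step 12 (dimerisation): risks are oligomerisation, a second intramolecular Michael addition (formal Diels–Alder adduct), and the wrong C1′ epimer. Fallback: a crossed coupling in which the lithium enolate of the saturated Mannich base 15 (no enone; deprotonates at C3) adds to 16, followed by MeI/DBU to unveil the exo-methylene of that unit.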